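(The runs are calculated with made-up constants; noise was put on by code.)

**Flat readings.** A flat column of readings invites the verdict that something has run out, but flatness gives no reason; the place of the line, as the charges change, comes nearer to one.

| setting | Tuesday's | Monday's | Sunday's | flask |
|---|---|---|---|---|
| Z | 20 mM | 20 mM | 40 mM | 20 mM |
| L | 0.34 mol% | 0.75 mol% | 0.5 mol% | 0.5 mol% |
| remark | run made earlier | run made earlier | run made earlier |  |
| time |  |  |  | 30 h |

| run | time / h | Z / % | E / % |
|---|---|---|---|
| Tuesday's | 2.50 | 80.2 | 11.0 |
| Tuesday's | 8.00 | 75.8 | 16.1 |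
| Tuesday's | 12.0 | 75.4 | 15.3 |
| Tuesday's | 20.0 | 75.4 | 16.2 |
| Tuesday's | 30.0 | 74.0 | 15.6 |
| Tuesday's | 40.0 | 74.8 | 16.9 |
| Monday's | 3.00 | 76.3 | 15.4 |
| Monday's | 5.00 | 75.0 | 16.7 |
| Monday's | 8.00 | 75.3 | 15.3 |
| Monday's | 12.0 | 75.7 | 15.9 |
| Monday's | 20.0 | 75.2 | 15.7 |
| Monday's | 40.0 | 75.7 | 16.0 |
| Sunday's | 3.00 | 75.1 | 15.9 |
| Sunday's | 5.00 | 75.4 | 15.8 |
| Sunday's | 10.0 | 75.8 | 15.7 |
| Sunday's | 20.0 | 75.6 | 15.6 |
| Sunday's | 40.0 | 75.1 | 16.3 |

(standard deviation of a reading: 0.5 percentage points)

* the state of affairs at 30 h: stopped, and by what, or still going (it is still moving / forward and back rates have come level / no working catalyst is left / all of Z has reacted)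
* part of the Z gone at 30 h
* the E standing at 30 h, as a percentage of the Z charged
* the D standing at 30 h, as a percentage of the Z charged

- what was read earlier has a scatter of 0.5 percentage points, one standard deviation
- the reaction counts as stopped when no species that holds the Z changes by six tenths of a point or more over the second half of the time

**Share left.** Monday's run carries twice the L of Tuesday's, yet their last readings leave 75.7 % and 74.8 % of Z. Sunday's run, with twice the Z, averages 75.4 % of Z and 15.9 % of E over its 5 readings. That Z reading is taken as the part of the charged Z still standing when forward and back rates have come level, the equilibrium position: the level share left.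

**Time ladder.** Tuesday's run has the lowest loading and shows the order. At 2.50 h, D, taken as the remainder of the charge, is 8.80 %, already near its level of 8.74 %, while E stands at 11.0 %. So in Tuesday's run D reads as coming first. In that run E still has 30.6 % of its way to its level to go, which reads as a half-life of 1.47 h. With speed taken in proportion to [L], and [L] held at its charge, the flask's half-life reckons to 0.996 h. The last rung is the 30 h itself, 30.1 such half-lives, so the flask should stand level, with 24.6 % of Z gone, 15.9 % of E and 8.74 % of D.

**The check.** In the forecast, forward and back rates have come level, with 24.6 % gone, 15.9 % of E and 8.7 % of D, since “The plateau is the same in all three runs”. In the flask, forward and back rates have come level, with 24.6 % gone, 15.8 % of E and 8.71 % of D.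

    Z + L ⇌ E + L, rate k1*[Z]*[L] forward; the back reaction follows from the equilibrium constant (K = 0.210, k = 12.0 M⁻¹ min⁻¹)
    E + L ⇌ D + L, rate k2*[L]*[E] forward; the back reaction follows from the equilibrium constant (K = 0.550, k = 85.0 M⁻¹ min⁻¹)
    D + L ⇌ Z + L, rate k3*[L]*[D] forward; the back reaction follows from the equilibrium constant (k = 420 M⁻¹ min⁻¹)
    L → G (k = 7.40 × 10⁻⁴ min⁻¹)

**Level kept.** At 30.0 h the flask holds 26.4 % of its catalyst as L and 73.6 % as G, and the exchange of D and Z, by that step alone and both ways together, still relaxes with a half-life of 0.934 h, short against the 30 h. Z in the flask stands there at 75.4 %, and the level share left, as read on Sunday's run, was 75.4 %. A neighbouring flask, charged alike but with 50 mM of Z, keeps 75 % of its Z at 30.0 h.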